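## Retrosynthetic overview

- The oxirane is made last, by catalyst-controlled epoxidation of the C10 vinyl group, the only electron-rich alkene left at that point.
- The γ-lactone and the enal both come from one double allylic oxidation of a bis-isopropenyl diol: C8–OH closes the lactone, while the C6 angelate keeps the other side open as the aldehyde.
- The axial C6–O comes from hydride reduction of a C6 ketone; the same ketone is used first to attach the C7 isopropenyl group in the equatorial position.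
- The C8/C9 cis-diol comes from the C9 ketone (enolate hydroxylation, then bulky hydride). C5 and C10 are set in one three-component coupling on an (S)-4-silyloxy-2-methylcyclohexenone (the proposed new step).
- Ring order: the cyclohexane is present in the purchased enone ketal, a temporary dioxolane protects the diol, the lactone closes in step 17 and the oxirane in step 18.

Assumption: compound 1, isopropenylmagnesium bromide, vinyl bromide, 2-bromopropene and angelic anhydride are purchased. Atom labels C1–C15 in the Why lines are the elemane numbers of the target (ring C5–C10 with C10 quaternary, oxirane C1–C2, enal C3/C4/C15, lactone C11–C13).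

## Route

Step 1
Reactants: 1 1,4-dioxaspiro[4.5]dec-6-en-8-one
Product: 2 (8S)-1,4-dioxaspiro[4.5]dec-6-en-8-ol
Conditions: (R)-2-methyl-CBS-oxazaborolidine (10 mol%), BH3·SMe2, THF, −30 °C; H2O work-up
Reagents that add atoms: none
Why: Corey–Bakshi–Shibata reduction in which the alkene arm of the enone acts as the large group, so hydride is delivered to the face that gives the (S)-allylic alcohol, the stereocentre (C6) that later directs C5 and C10.

Step 2
Reactants: 2 (8S)-1,4-dioxaspiro[4.5]dec-6-en-8-ol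
Product: 3 tert-butyl[(8S)-1,4-dioxaspiro[4.5]dec-6-en-8-yloxy]dimethylsilane
Conditions: TBSCl, imidazole, DMF, rt
Reagents that add atoms: tert-butyldimethylsilyl chloride CC(C)(C)[Si](C)(C)Cl
Why: Standard silyl ether formation on an unhindered secondary alcohol, with no change at the stereocentre.

Step 3
Reactants: 3 tert-butyl[(8S)-1,4-dioxaspiro[4.5]dec-6-en-8-yloxy]dimethylsilane
Product: 4 (4S)-4-[(tert-butyldimethylsilyl)oxy]cyclohex-2-en-1-one
Conditions: PPTS (cat.), THF–H2O 4:1, 40 °C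
Reagents that add atoms: water O
Why: Acid-catalysed hydrolysis of the allylic dioxolane unveils the enone while the silyl ether and its stereocentre are untouched.

Step 4
Reactants: 4 (4S)-4-[(tert-butyldimethylsilyl)oxy]cyclohex-2-en-1-one
Product: 5 (4S)-4-[(tert-butyldimethylsilyl)oxy]-2-iodocyclohex-2-en-1-one
Conditions: I2, pyridine, CH2Cl2, 0 °C to rt
Reagents that add atoms: iodine II
Why: Johnson α-iodination of an enone (pyridine conjugate addition, enolate iodination, elimination) is routine for 4-silyloxycyclohexenones.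

Step 5
Reactants: 5 (4S)-4-[(tert-butyldimethylsilyl)oxy]-2-iodocyclohex-2-en-1-one
Product: 6 (4S)-4-[(tert-butyldimethylsilyl)oxy]-2-methylcyclohex-2-en-1-one
Conditions: Me4Sn, Pd(PPh3)4 (5 mol%), CuI (10 mol%), NMP, 60 °C
Reagents that add atoms: tetramethylstannane C[Sn](C)(C)C
Why: Stille coupling of an α-iodoenone installs the C14 methyl group on sp2 carbon, so the later enolate is regiodefined.

Step 6
Reactants: 6 (4S)-4-[(tert-butyldimethylsilyl)oxy]-2-methylcyclohex-2-en-1-one
Product: 8 (2S,3S,4S)-4-[(tert-butyldimethylsilyl)oxy]-2-ethenyl-2-methyl-3-(prop-1-en-2-yl)cyclohexan-1-one, via bromomagnesium enolate 7 (not isolated)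
Conditions: isopropenylmagnesium bromide, CuBr·SMe2 (10 mol%), THF, −78 to −30 °C; then vinyl bromide, Pd2(dba)3 (2.5 mol%), P(t-Bu)3 (6 mol%), −30 °C to rt
Reagents that add atoms: isopropenylmagnesium bromide CC(=C)[Mg]Br; vinyl bromide C=CBr
Why: Proposed new method: a one-pot copper-catalysed conjugate alkenylation followed by palladium-catalysed α-vinylation of the resulting enolate, in which the cuprate adds to C5 anti to the pseudoaxial γ-silyloxy group, the regiodefined tetrasubstituted bromomagnesium enolate 7 transmetallates to the vinylpalladium bromide formed by oxidative addition of zerovalent palladium to vinyl bromide, and reductive elimination from the C-bound palladium enolate on the face opposite the new isopropenyl group builds the C10 quaternary centre with vinyl trans to isopropenyl (the bulky P(t-Bu)3 favours reductive elimination over β-hydride elimination), the closest known reaction types being the palladium-catalysed α-vinylation of preformed lithium ketone enolates with vinyl bromides and the palladium-catalysed allylation of conjugate-addition enolates.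

Step 7
Reactants: 8 (2S,3S,4S)-4-[(tert-butyldimethylsilyl)oxy]-2-ethenyl-2-methyl-3-(prop-1-en-2-yl)cyclohexan-1-one
Product: 10 (2S,3S,4S,6R)-4-[(tert-butyldimethylsilyl)oxy]-2-ethenyl-6-hydroxy-2-methyl-3-(prop-1-en-2-yl)cyclohexan-1-one, via potassium enolate 9 (not isolated)
Conditions: KN(SiMe3)2, THF, −78 °C; then 3-phenyl-2-(phenylsulfonyl)oxaziridine, −78 °C; H2O work-up
Reagents that add atoms: 3-phenyl-2-(phenylsulfonyl)oxaziridine O=S(=O)(N1OC1c1ccccc1)c1ccccc1
Why: Davis enolate hydroxylation, where C8 is the only enolisable position and the oxaziridine approaches the enolate face opposite the axial C10 methyl group, giving the equatorial C8–OH (also the thermodynamic epimer) without touching the isolated alkenes.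

Step 8
Reactants: 10 (2S,3S,4S,6R)-4-[(tert-butyldimethylsilyl)oxy]-2-ethenyl-6-hydroxy-2-methyl-3-(prop-1-en-2-yl)cyclohexan-1-one
Product: 11 (1R,2S,3S,4S,5S)-5-[(tert-butyldimethylsilyl)oxy]-3-ethenyl-3-methyl-4-(prop-1-en-2-yl)cyclohexane-1,2-diol
Conditions: Li(s-Bu)3BH (2.5 equiv), THF, −78 °C; H2O work-up
Reagents that add atoms: none
Why: Bulky-hydride ketone reduction by equatorial attack, as with 2-alkoxycyclohexanones and 4,4-dimethyl-3-keto terpenoids, gives the axial C9–OH cis to the C8–OH.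

Step 9
Reactants: 11 (1R,2S,3S,4S,5S)-5-[(tert-butyldimethylsilyl)oxy]-3-ethenyl-3-methyl-4-(prop-1-en-2-yl)cyclohexane-1,2-diol
Product: 12 tert-butyl{[(3aS,4S,5S,6S,7aR)-4-ethenyl-2,2,4-trimethyl-5-(prop-1-en-2-yl)hexahydro-1,3-benzodioxol-6-yl]oxy}dimethylsilane
Conditions: Me2C(OMe)2, PPTS (cat.), CH2Cl2, rt
Reagents that add atoms: 2,2-dimethoxypropane COC(C)(C)OC
Why: Acetonide formation is specific for the cis (axial/equatorial) 1,2-diol and locks the chair that later controls C7 and C6.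

Step 10
Reactants: 12 tert-butyl{[(3aS,4S,5S,6S,7aR)-4-ethenyl-2,2,4-trimethyl-5-(prop-1-en-2-yl)hexahydro-1,3-benzodioxol-6-yl]oxy}dimethylsilane
Product: 13 (3aS,4S,5S,6S,7aR)-4-ethenyl-2,2,4-trimethyl-5-(prop-1-en-2-yl)hexahydro-1,3-benzodioxol-6-ol
Conditions: Bu4NF, THF, rt
Reagents that add atoms: none
Why: Fluoride desilylation frees the C6 hydroxyl, whose directing role is finished, with no other fluoride-labile group present.

Step 11
Reactants: 13 (3aS,4S,5S,6S,7aR)-4-ethenyl-2,2,4-trimethyl-5-(prop-1-en-2-yl)hexahydro-1,3-benzodioxol-6-ol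
Product: 14 (3aR,6S,7S,7aS)-7-ethenyl-2,2,7-trimethyl-6-(prop-1-en-2-yl)hexahydro-1,3-benzodioxol-5-one
Conditions: Dess–Martin periodinane, CH2Cl2, rt
Reagents that add atoms: none
Why: Dess–Martin oxidation under near-neutral conditions gives the C6 ketone without moving the β,γ-alkene of the C5 isopropenyl group into conjugation.

Step 12
Reactants: 14 (3aR,6S,7S,7aS)-7-ethenyl-2,2,7-trimethyl-6-(prop-1-en-2-yl)hexahydro-1,3-benzodioxol-5-one
Product: 16 (3aR,4R,6S,7S,7aS)-7-ethenyl-2,2,7-trimethyl-4,6-di(prop-1-en-2-yl)hexahydro-1,3-benzodioxol-5-one, via lithium enolate 15 (not isolated)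
Conditions: LiN(SiMe3)2, THF, −78 °C; then 2-bromopropene, Pd2(dba)3 (2.5 mol%), P(t-Bu)3 (6 mol%), −78 °C to rt; H2O work-up
Reagents that add atoms: 2-bromopropene CC(Br)=C
Why: Palladium-catalysed α-alkenylation of a ketone enolate, where kinetic deprotonation occurs at the C7 methylene rather than the hindered C5 methine, and the new enolisable α-centre is protonated from the axial face so the C7 isopropenyl group ends up equatorial and cis to the C5 group, in the chair fixed by the cis-fused acetonide and the axial methyl.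

Step 13
Reactants: 16 (3aR,4R,6S,7S,7aS)-7-ethenyl-2,2,7-trimethyl-4,6-di(prop-1-en-2-yl)hexahydro-1,3-benzodioxol-5-one
Product: 17 (3aR,4S,5S,6S,7S,7aS)-7-ethenyl-2,2,7-trimethyl-4,6-di(prop-1-en-2-yl)hexahydro-1,3-benzodioxol-5-ol
Conditions: Li(s-Bu)3BH, THF, −78 °C; H2O work-up
Reagents that add atoms: none
Why: Bulky-hydride reduction by equatorial attack, the axial trajectory being blocked by the syn-axial C10 methyl, gives the axial C6–OH cis to both flanking isopropenyl groups.

Step 14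
Reactants: 17 (3aR,4S,5S,6S,7S,7aS)-7-ethenyl-2,2,7-trimethyl-4,6-di(prop-1-en-2-yl)hexahydro-1,3-benzodioxol-5-ol
Product: 19 (3aR,4S,5S,6S,7S,7aS)-7-ethenyl-2,2,7-trimethyl-4,6-di(prop-1-en-2-yl)hexahydro-1,3-benzodioxol-5-yl (2Z)-2-methylbut-2-enoate, via lithium alkoxide 18 (not isolated)
Conditions: LiN(SiMe3)2, THF, −78 °C; then angelic anhydride, −78 to 0 °C
Reagents that add atoms: angelic anhydride C/C=C(/C)C(=O)OC(=O)/C(C)=C\C
Why: Acylation of a preformed lithium alkoxide with the anhydride is the most forcing low-temperature esterification for a hindered axial alcohol and avoids the heat and nucleophilic catalysts that isomerise angelate to tiglate.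

Step 15
Reactants: 19 (3aR,4S,5S,6S,7S,7aS)-7-ethenyl-2,2,7-trimethyl-4,6-di(prop-1-en-2-yl)hexahydro-1,3-benzodioxol-5-yl (2Z)-2-methylbut-2-enoate
Product: 20 (1S,2S,3S,4S,5R,6R)-3-ethenyl-4,5-dihydroxy-3-methyl-2,6-di(prop-1-en-2-yl)cyclohexyl (2Z)-2-methylbut-2-enoate
Conditions: AcOH–H2O–THF 3:1:1, 45 °C
Reagents that add atoms: none
Why: Mild acidic acetonide hydrolysis frees the C8/C9 diol while the hindered conjugated ester and the alkenes are stable.

Step 16
Reactants: 20 (1S,2S,3S,4S,5R,6R)-3-ethenyl-4,5-dihydroxy-3-methyl-2,6-di(prop-1-en-2-yl)cyclohexyl (2Z)-2-methylbut-2-enoate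
Product: 21 (1S,2S,3S,4S,5R,6R)-3-ethenyl-4,5-dihydroxy-2,6-bis(3-hydroxyprop-1-en-2-yl)-3-methylcyclohexyl (2Z)-2-methylbut-2-enoate
Conditions: SeO2 (0.3 equiv), t-BuOOH, CH2Cl2, 0 °C to rt
Reagents that add atoms: tert-butyl hydroperoxide CC(C)(C)OO
Why: Selenium dioxide/tert-butyl hydroperoxide allylic oxidation (ene reaction then [2,3]-shift) hydroxylates the methyl of each isopropenyl group, while the vinyl group has no allylic hydrogen and the conjugated angelate is deactivated.

Step 17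
Reactants: 21 (1S,2S,3S,4S,5R,6R)-3-ethenyl-4,5-dihydroxy-2,6-bis(3-hydroxyprop-1-en-2-yl)-3-methylcyclohexyl (2Z)-2-methylbut-2-enoate
Product: 24 (3aS,4S,5R,6S,7S,7aR)-6-ethenyl-7-hydroxy-6-methyl-3-methylidene-2-oxo-5-(3-oxoprop-1-en-2-yl)octahydro-1-benzofuran-4-yl (2Z)-2-methylbut-2-enoate, via dialdehyde 22 (not isolated), via lactol 23 (not isolated)
Conditions: MnO2 (excess), CH2Cl2, rt
Reagents that add atoms: none
Why: Manganese dioxide oxidises only allylic alcohols, so both primary alcohols become enals, the C12 aldehyde is trapped by the adjacent equatorial C8–OH as an allylic lactol that is oxidised on to the trans-fused α-methylene lactone, and the C3 aldehyde stays an enal because C6 is acylated and C9–OH is trans-1,3 to it.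

Step 18
Reactants: 24 (3aS,4S,5R,6S,7S,7aR)-6-ethenyl-7-hydroxy-6-methyl-3-methylidene-2-oxo-5-(3-oxoprop-1-en-2-yl)octahydro-1-benzofuran-4-yl (2Z)-2-methylbut-2-enoate
Product: 25 (3aS,4S,5R,6S,7S,7aR)-7-hydroxy-6-methyl-3-methylidene-6-[(2R)-oxiran-2-yl]-2-oxo-5-(3-oxoprop-1-en-2-yl)octahydro-1-benzofuran-4-yl (2Z)-2-methylbut-2-enoate
Conditions: Ti(OiPr)4 (10 mol%), chiral cis-1,2-diaminocyclohexane salalen ligand (10 mol%, the enantiomer that turns 1-octene into (R)-1,2-epoxyoctane), 30% aq. H2O2, CH2Cl2, rt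
Reagents that add atoms: hydrogen peroxide OO
Why: Titanium salalen/hydrogen peroxide asymmetric epoxidation is selective for unconjugated terminal alkenes, so only the vinyl group reacts and the catalyst sets C1 as R, the three conjugated alkenes being inert to this electrophilic oxidant.

## Compound list

1 | 1,4-dioxaspiro[4.5]dec-6-en-8-one | O=C1CCC2(OCCO2)C=C1 | starting material
2 | (8S)-1,4-dioxaspiro[4.5]dec-6-en-8-ol | C1C[C@H](O)C=CC12OCCO2 | intermediate
3 | tert-butyl[(8S)-1,4-dioxaspiro[4.5]dec-6-en-8-yloxy]dimethylsilane | C1C[C@H](O[Si](C)(C)C(C)(C)C)C=CC12OCCO2 | intermediate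
4 | (4S)-4-[(tert-butyldimethylsilyl)oxy]cyclohex-2-en-1-one | C1C[C@H](O[Si](C)(C)C(C)(C)C)C=CC1=O | intermediate
5 | (4S)-4-[(tert-butyldimethylsilyl)oxy]-2-iodocyclohex-2-en-1-one | C1C[C@H](O[Si](C)(C)C(C)(C)C)C=C(I)C1=O | intermediate
6 | (4S)-4-[(tert-butyldimethylsilyl)oxy]-2-methylcyclohex-2-en-1-one | C1C[C@H](O[Si](C)(C)C(C)(C)C)C=C(C)C1=O | intermediate
7 | bromo{[(3S,4S)-4-[(tert-butyldimethylsilyl)oxy]-2-methyl-3-(prop-1-en-2-yl)cyclohex-1-en-1-yl]oxy}magnesium (bromomagnesium enolate) | C1C[C@H](O[Si](C)(C)C(C)(C)C)[C@@H](C(C)=C)C(C)=C1O[Mg]Br | intermediate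
8 | (2S,3S,4S)-4-[(tert-butyldimethylsilyl)oxy]-2-ethenyl-2-methyl-3-(prop-1-en-2-yl)cyclohexan-1-one | C1C[C@H](O[Si](C)(C)C(C)(C)C)[C@@H](C(C)=C)[C@](C)(C=C)C1=O | intermediate
9 | potassium (4S,5S,6S)-4-[(tert-butyldimethylsilyl)oxy]-6-ethenyl-6-methyl-5-(prop-1-en-2-yl)cyclohex-1-en-1-olate (potassium enolate) | C=1C[C@H](O[Si](C)(C)C(C)(C)C)[C@@H](C(C)=C)[C@](C)(C=C)C=1O[K] | intermediate
10 | (2S,3S,4S,6R)-4-[(tert-butyldimethylsilyl)oxy]-2-ethenyl-6-hydroxy-2-methyl-3-(prop-1-en-2-yl)cyclohexan-1-one | O[C@@H]1C[C@H](O[Si](C)(C)C(C)(C)C)[C@@H](C(C)=C)[C@](C)(C=C)C1=O | intermediate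
11 | (1R,2S,3S,4S,5S)-5-[(tert-butyldimethylsilyl)oxy]-3-ethenyl-3-methyl-4-(prop-1-en-2-yl)cyclohexane-1,2-diol | O[C@@H]1C[C@H](O[Si](C)(C)C(C)(C)C)[C@@H](C(C)=C)[C@](C)(C=C)[C@@H]1O | intermediate
12 | tert-butyl{[(3aS,4S,5S,6S,7aR)-4-ethenyl-2,2,4-trimethyl-5-(prop-1-en-2-yl)hexahydro-1,3-benzodioxol-6-yl]oxy}dimethylsilane | CC1(C)O[C@@H]2C[C@H](O[Si](C)(C)C(C)(C)C)[C@@H](C(C)=C)[C@](C)(C=C)[C@@H]2O1 | intermediate
13 | (3aS,4S,5S,6S,7aR)-4-ethenyl-2,2,4-trimethyl-5-(prop-1-en-2-yl)hexahydro-1,3-benzodioxol-6-ol | CC1(C)O[C@@H]2C[C@H](O)[C@@H](C(C)=C)[C@](C)(C=C)[C@@H]2O1 | intermediate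
14 | (3aR,6S,7S,7aS)-7-ethenyl-2,2,7-trimethyl-6-(prop-1-en-2-yl)hexahydro-1,3-benzodioxol-5-one | CC1(C)O[C@@H]2CC(=O)[C@@H](C(C)=C)[C@](C)(C=C)[C@@H]2O1 | intermediate
15 | lithium (3aR,6S,7S,7aS)-7-ethenyl-2,2,7-trimethyl-6-(prop-1-en-2-yl)-3a,6,7,7a-tetrahydro-1,3-benzodioxol-5-olate (lithium enolate) | CC1(C)O[C@@H]2C=C(O[Li])[C@@H](C(C)=C)[C@](C)(C=C)[C@@H]2O1 | intermediate
16 | (3aR,4R,6S,7S,7aS)-7-ethenyl-2,2,7-trimethyl-4,6-di(prop-1-en-2-yl)hexahydro-1,3-benzodioxol-5-one | CC1(C)O[C@@H]2[C@@H](C(C)=C)C(=O)[C@@H](C(C)=C)[C@](C)(C=C)[C@@H]2O1 | intermediate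
17 | (3aR,4S,5S,6S,7S,7aS)-7-ethenyl-2,2,7-trimethyl-4,6-di(prop-1-en-2-yl)hexahydro-1,3-benzodioxol-5-ol | CC1(C)O[C@@H]2[C@@H](C(C)=C)[C@@H](O)[C@@H](C(C)=C)[C@](C)(C=C)[C@@H]2O1 | intermediate
18 | lithium (3aR,4S,5S,6S,7S,7aS)-7-ethenyl-2,2,7-trimethyl-4,6-di(prop-1-en-2-yl)hexahydro-1,3-benzodioxol-5-olate (lithium alkoxide) | CC1(C)O[C@@H]2[C@@H](C(C)=C)[C@@H](O[Li])[C@@H](C(C)=C)[C@](C)(C=C)[C@@H]2O1 | intermediate
19 | (3aR,4S,5S,6S,7S,7aS)-7-ethenyl-2,2,7-trimethyl-4,6-di(prop-1-en-2-yl)hexahydro-1,3-benzodioxol-5-yl (2Z)-2-methylbut-2-enoate | CC1(C)O[C@@H]2[C@@H](C(C)=C)[C@@H](OC(=O)/C(C)=C\C)[C@@H](C(C)=C)[C@](C)(C=C)[C@@H]2O1 | intermediate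
20 | (1S,2S,3S,4S,5R,6R)-3-ethenyl-4,5-dihydroxy-3-methyl-2,6-di(prop-1-en-2-yl)cyclohexyl (2Z)-2-methylbut-2-enoate | O[C@@H]1[C@@H](C(C)=C)[C@@H](OC(=O)/C(C)=C\C)[C@@H](C(C)=C)[C@](C)(C=C)[C@@H]1O | intermediate
21 | (1S,2S,3S,4S,5R,6R)-3-ethenyl-4,5-dihydroxy-2,6-bis(3-hydroxyprop-1-en-2-yl)-3-methylcyclohexyl (2Z)-2-methylbut-2-enoate | O[C@@H]1[C@@H](C(=C)CO)[C@@H](OC(=O)/C(C)=C\C)[C@@H](C(=C)CO)[C@](C)(C=C)[C@@H]1O | intermediate
22 | (1S,2R,3S,4S,5R,6R)-3-ethenyl-4,5-dihydroxy-3-methyl-2,6-bis(3-oxoprop-1-en-2-yl)cyclohexyl (2Z)-2-methylbut-2-enoate (dialdehyde) | O[C@@H]1[C@@H](C(=C)C=O)[C@@H](OC(=O)/C(C)=C\C)[C@@H](C(=C)C=O)[C@](C)(C=C)[C@@H]1O | intermediate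
23 | (3aS,4S,5R,6S,7S,7aR)-6-ethenyl-2,7-dihydroxy-6-methyl-3-methylidene-5-(3-oxoprop-1-en-2-yl)octahydro-1-benzofuran-4-yl (2Z)-2-methylbut-2-enoate (lactol, both C2 epimers) | C=C1C(O)O[C@@H]2[C@@H]1[C@@H](OC(=O)/C(C)=C\C)[C@@H](C(=C)C=O)[C@](C)(C=C)[C@@H]2O | intermediate
24 | (3aS,4S,5R,6S,7S,7aR)-6-ethenyl-7-hydroxy-6-methyl-3-methylidene-2-oxo-5-(3-oxoprop-1-en-2-yl)octahydro-1-benzofuran-4-yl (2Z)-2-methylbut-2-enoate | C=C1C(=O)O[C@@H]2[C@@H]1[C@@H](OC(=O)/C(C)=C\C)[C@@H](C(=C)C=O)[C@](C)(C=C)[C@@H]2O | intermediate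
25 | (3aS,4S,5R,6S,7S,7aR)-7-hydroxy-6-methyl-3-methylidene-6-[(2R)-oxiran-2-yl]-2-oxo-5-(3-oxoprop-1-en-2-yl)octahydro-1-benzofuran-4-yl (2Z)-2-methylbut-2-enoate | C=C1C(=O)O[C@@H]2[C@@H]1[C@@H](OC(=O)/C(C)=C\C)[C@@H](C(=C)C=O)[C@](C)([C@@H]1CO1)[C@@H]2O | target

## Step count and risks

Total step count: 18. Longest linear sequence: 18 steps (fully linear from 1).

The three steps most likely to fail:

Step 6, the proposed new step. The magnesium enolate may transmetallate poorly, the palladium enolate may undergo β-hydride elimination back to an enone, or leftover Grignard reagent may consume the vinyl bromide. The fallback uses known chemistry, sets out from 6 and comes back at 8. The same CuBr·SMe2-catalysed addition of isopropenylmagnesium bromide is run, then ZnCl2 and acetaldehyde are added at −78 °C; this tandem conjugate addition–aldol reaction gives the 2-(1-hydroxyethyl) ketone F1, with the new C–C bond again trans to the isopropenyl group. Burgess dehydration of the 2-(1-hydroxyethyl) ketone F1 (toluene, 70 °C) can only eliminate toward the methyl group, because C10 is quaternary, and gives 8.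

Step 12. The lithium enolate carries a β-oxygen (C8) that could be expelled on warming, the enolate could equilibrate toward C5 and drag the C5 isopropenyl alkene into conjugation, and Heck-type side reactions are possible. The fallback sets out from 14 and comes back at 16 by an aldol condensation followed by deconjugation. LiN(SiMe3)2 and acetone at −78 °C give the tertiary aldol F2. MsCl/Et3N then DBU convert the tertiary aldol F2 into the isopropylidene enone F3. LiN(i-Pr)2 at −78 °C then removes a γ-hydrogen of the isopropylidene enone F3, and kinetic α-protonation of the dienolate with AcOH at −78 °C (the pulegone-to-isopulegone type deconjugation) delivers the equatorial isopropenyl ketone 16.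

Step 18. The catalyst system is established for simple 1-alkenes, but this vinyl group sits on a quaternary carbon next to a free hydroxyl, so it may be slow or mismatched with the substrate, and the enal may suffer from peroxide. The fallback sets out from 24 and comes back at 25 by replacing asymmetric induction with resolution. Dimethyldioxirane (acetone, 0 °C) epoxidises the vinyl group without face control and gives 25 mixed with the (2S)-oxirane epimer F4. Hydrolytic kinetic resolution of the mixture with the enantiomer of (salen)Co(OAc) (trivalent cobalt) that hydrolyses (S)-configured terminal epoxides, and 0.6 equiv of water, opens only the (2S)-oxirane epimer F4 to the 1,2-diol F5, and 25 is separated from the 1,2-diol F5 by chromatography.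

Further compounds
F1 | step 6 | 4-[(tert-butyldimethylsilyl)oxy]-2-(1-hydroxyethyl)-2-methyl-3-(prop-1-en-2-yl)cyclohexan-1-one (ring stereocentres arranged as in 8, both carbinol epimers) | C1C[C@H](O[Si](C)(C)C(C)(C)C)[C@@H](C(C)=C)[C@](C)(C(C)O)C1=O
F2 | step 12 | 7-ethenyl-4-(2-hydroxypropan-2-yl)-2,2,7-trimethyl-6-(prop-1-en-2-yl)hexahydro-1,3-benzodioxol-5-one (other stereocentres as in 14, both C4 epimers) | CC1(C)O[C@@H]2C(C(C)(C)O)C(=O)[C@@H](C(C)=C)[C@](C)(C=C)[C@@H]2O1
F3 | step 12 | (3aR,6S,7S,7aS)-7-ethenyl-2,2,7-trimethyl-4-(propan-2-ylidene)-6-(prop-1-en-2-yl)tetrahydro-1,3-benzodioxol-5(4H)-one | CC1(C)O[C@@H]2C(=C(C)C)C(=O)[C@@H](C(C)=C)[C@](C)(C=C)[C@@H]2O1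
F4 | step 18 | (2S)-oxiranyl epimer of 25 | C=C1C(=O)O[C@@H]2[C@@H]1[C@@H](OC(=O)/C(C)=C\C)[C@@H](C(=C)C=O)[C@](C)([C@H]1CO1)[C@@H]2O
F5 | step 18 | 6-[(1S)-1,2-dihydroxyethyl] analogue of 25 (oxirane of F4 opened by water) | C=C1C(=O)O[C@@H]2[C@@H]1[C@@H](OC(=O)/C(C)=C\C)[C@@H](C(=C)C=O)[C@](C)([C@H](O)CO)[C@@H]2O
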